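## Structural features

The target is a chroman-4-one: benzene ring A (C4a, C5 to C8, C8a) is fused through the C4a–C8a bond to the dihydropyranone ring B (O1, C2, C3, C4). Ring A carries oxygen at C8a (O1) and at C6 (free phenol) in a 1,4 relationship, bromine at C7 beside the phenol, and hydrogen at C5 and C8. C2 is the only stereocentre, a fully substituted (R)-configured ether carbon bearing methyl, the C3 methylene and a 4-hydroxy-4-methylpentyl chain; with no neighbouring centre to relay from, it must be bought or made in the absolute sense. The fragile groups are the β-aryloxy ketone (base can open O1–C2 by retro-oxa-Michael elimination and so racemise C2), the tertiary alcohol (acid), the aryl bromide (reduction, zerovalent metals) and the electron-rich para-alkoxyphenol (oxidants, radicals). The real difficulty is to combine a quaternary oxygen-bearing stereocentre with an unambiguous placing of O, O and Br on ring A. The key step exploits the fact that C8a(O1), C8(H), C7(Br) and C6(O) are the four carbons of a 3,6-dioxygenated 4-bromopyridazine and that C4a–C5 can come from a terminal alkyne, so ring A is built rather than substituted. C2 with its methyl group, its oxygen and the six-carbon chain is the carbinol carbon of (R)-linalool, whose vinyl group supplies C3 and C4.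

## Logic of the disconnections

18 to 17. The phenolic O–CH2 (benzylic) bond at C6 is cut. The para-alkoxyphenol is the most oxidisable part of the molecule and a radical-chain inhibitor, so it is uncovered last. Nothing is gained in the skeleton, but every earlier step then works on a masked phenol. The forward cleavage must be neutral and must leave C7–Br, the tertiary alcohol and the β-aryloxy ketone alone.

17 to 16. The C–O bond of the tertiary alcohol is cut (Markovnikov hydration retron). The side chain becomes the 4-methylpent-3-enyl group that 1 already contains. The forward hydration must work without acid and without reducing C4=O or C7–Br.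

16 to 15 to 14. C4=O is taken back to the carbinol and then to its silyl ether. A ketone at C4 before ring closure would mean a β-heteroaryloxy ynone, which is prone to elimination and has an electron-poor alkyne; as a silyl ether C4 is an inert spectator. The demand is order: fluoride must act before the ketone exists, and both C4 epimers must oxidise.

14 to 12 (through 13). C4a–C8a and C5–C6 are cut and N2 is put back between C8a and C6. Both rings open at once: ring A becomes a pyridazine that already holds O1, the C6 oxygen and bromine in fixed positions, and C4a–C5 becomes a terminal alkyne. The forward step must outrun thermal loss of the tertiary ether, and the tether must dictate the regiochemistry.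

12 to 11 to 10. The O–Si bond is cut, then the C–C bond between the carbinol carbon and the alkyne. A two-carbon acetylide nucleophile and an aldehyde result. The nucleophile must be weakly basic, because the aldehyde carries a leaving group on its β-carbon; no stereocontrol is required.

10 to 9 to 7 (through 8). The aldehyde is taken back to the primary alcohol and this to the vinyl group (anti-Markovnikov hydration retron). This reaches the vinyl group of 1. The hydroboration must tell the monosubstituted from the trisubstituted alkene and tolerate a tertiary allylic heteroaryl ether.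

7 to 5 (through 6). The C–Br bond on the pyridazine is cut. Bromine has to be introduced after both alkoxide substitutions, because a 4-halogen on a pyridazine is itself displaced by alkoxides. The forward deprotonation must occur beside the benzyloxy group and not beside the tertiary alkoxy group.

5 to 1, 2 and 3 (through 4). Both heteroaryl C–O bonds are cut, giving three commercial materials and a bought stereocentre. Both ethers are made on 1 itself so that no silyl ether ever sits 1,3 to the tertiary alkoxide (no silyl transfer) and so that the alkyne can later be introduced unprotected, which saves a C-silyl protection and its removal. The hindered tertiary alkoxide must go first, onto the more electrophilic dihalide, and the carbinol C–O bond of 1 is never broken.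

## Other disconnections considered

Alternative 1: The cut is O1–C2 together with the first C–C bond of the side chain. The phenol A2 would be treated with Pd(OCOCF3)2 and a chiral bis(oxazoline) ligand under reoxidising conditions. 6-exo oxypalladation of the 1,1-disubstituted alkene by divalent palladium would create C2 and a primary alkylpalladium without β-hydrogen, which inserts methyl vinyl ketone A3 and eliminates to the enone A1.
- In favour: C2 is set catalytically at moderate temperature, three side-chain carbons arrive in the same step, and no thermally fragile ether is heated. On mildness and on independence from the optical purity of a chiral-pool material it is the better plan.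
- Against: A1 is a chroman, so C4 must later be oxidised at a benzylic methylene of an electron-rich bromoarene. The enone must be saturated without touching C7–Br and a methyl nucleophile added. Zerovalent palladium formed in each turnover can insert into C7–Br before it is reoxidised. Ring A with its O, O, Br pattern must first be made by classical arene chemistry with its own regiochemical questions. The facial selectivity rests on a ligand match for a substrate carrying bromine and a bulky silyloxy group.
- Comparison: both plans close ring B, but the chosen plan also makes ring A and fixes the bromine position by construction. The step count is about equal (roughly four steps to A2, the key step, then four or five). The chosen plan is worse on temperature and better on the oxidation state at C4 and on the security of the C2 configuration.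

Alternative 2: The cut is C2–C3. The diazoketone A5 would be decomposed by dirhodium tetraacetate, Rh2(OAc)4; the carbenoid at C3 would insert into the oxygen-activated C2–H bond with retention to give the chromanone A4.
- In favour: the ketone is formed directly (better than the chosen plan, which needs desilylation and oxidation), the step runs at ambient temperature, and the insertion is stereospecific, so a simple enantiopure secondary alcohol becomes the quaternary centre. On stereochemical security the two plans are equal in principle. The acetal and silyl ether of A4 could fall together in one mild acidic step.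
- Against: the C–H bond is tertiary and hindered, and the closure is six-membered, whereas carbenoids prefer five-membered transition states. Attack on the ether oxygen to form an oxonium ylide (leading to a benzofuranone after a 1,2-shift), addition to the aromatic ring and carbene dimerisation are the expected competitors. A5 needs diazomethane-type reagents, a fully substituted salicylic acid and an aryl ether of a chiral secondary alcohol.
- Comparison: milder and better in oxidation-state economy, less predictable in chemoselectivity, comparable in overall length because the saving after the key step is spent before it.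

Alternative 3: The cut is C3–C4 and C4–C4a with carbon monoxide A8 as the C4 source. Zerovalent palladium with a chiral ligand would insert into the C4a–I bond of the achiral aryl iodide A7, activate one of the two enantiotopic methyl groups through a six-membered palladacycle, insert A8 and reductively eliminate to A6.
- In favour: the precursor is achiral and simple, two C–C bonds and the ketone arise in one step, and the plan is the shortest on paper. On step economy and oxidation state it is the better plan.
- Against: enantiotopic methyl discrimination in a carbonylative closure to a six-membered ketone has no close model. Direct C–H arylation without carbonyl insertion would give a dihydrobenzofuran. C7–Br competes for zerovalent palladium. Making the tertiary aryl ether A7 on an electron-rich polyhalogenated arene is itself hard.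
- Comparison: the chosen plan is longer and thermally harsher, but its C2 configuration is not at stake and its bromine never meets a low-valent metal.

Key step: step 7

Remark on the chemistry: the carbinol carbon that becomes C4 is formed without stereocontrol and is carried as both epimers, because step 9 erases it. The SMILES of 11 to 15 leave it unmarked; the (3S,5R) silyl ether and its (2R,4S) cycloadduct are one member of each pair. The enantiomeric purity of 18 cannot exceed that of the commercial 1.

## Route

Step 1
Reactants: 1 (R)-linalool; 2 3,6-dichloropyridazine; 3 4-methoxybenzyl alcohol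
Product: 5 3-{[(3R)-3,7-dimethylocta-1,6-dien-3-yl]oxy}-6-(4-methoxybenzyloxy)pyridazine, via monochloro ether 4 (not isolated)
Conditions: 1, KN(SiMe3)2, THF, 0 °C; 2, 0 °C to rt; then 3 premixed with KN(SiMe3)2, THF, 50 °C
Reagents that add atoms: none
Why: Two nucleophilic aromatic substitutions (addition–elimination); the hindered tertiary alkoxide is spent on the more electrophilic dichloride, and the deactivated monochloride 4 should still accept the unhindered primary alkoxide on warming. The stereocentre is the carbinol carbon of the nucleophile, its C–O bond is never broken, and (R) is retained.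

Step 2
Reactants: 5 3-{[(3R)-3,7-dimethylocta-1,6-dien-3-yl]oxy}-6-(4-methoxybenzyloxy)pyridazine
Product: 7 4-bromo-6-{[(3R)-3,7-dimethylocta-1,6-dien-3-yl]oxy}-3-(4-methoxybenzyloxy)pyridazine, via pyridazin-4-ylmagnesium chloride 6 (not isolated)
Conditions: TMPMgCl·LiCl, THF, −40 to −10 °C; then BrCl2CCCl2Br, −40 °C to rt
Reagents that add atoms: 1,2-dibromo-1,1,2,2-tetrachloroethane, BrC(Cl)(Cl)C(Cl)(Cl)Br
Why: Directed magnesiation of an alkoxydiazine with a hindered amide base, then electrophilic bromination of the heteroarylmagnesium. Deprotonation should favour C4, beside the accessible primary benzyloxy oxygen that can guide the base, over C5 beside the congested tertiary alkoxy oxygen. Bromine is introduced only now because a 4-halogen on a pyridazine would not survive the alkoxides of step 1.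

Step 3
Reactants: 7 4-bromo-6-{[(3R)-3,7-dimethylocta-1,6-dien-3-yl]oxy}-3-(4-methoxybenzyloxy)pyridazine
Product: 9 (3R)-3-{[5-bromo-6-(4-methoxybenzyloxy)pyridazin-3-yl]oxy}-3,7-dimethyloct-6-en-1-ol, via B-alkyl-9-borabicyclononane 8 (not isolated)
Conditions: 9-BBN, THF, 0 °C to rt; then NaBO3·4H2O, THF/H2O, rt
Reagents that add atoms: sodium perborate, [Na+].[Na+].O[B-]1(O)OO[B-](O)(O)OO1
Why: Hydroboration–oxidation; 9-BBN adds to the monosubstituted vinyl group far faster than to the trisubstituted alkene and places boron on the terminal carbon. Perborate oxidises the borane under mild conditions that should spare the bromopyridazine and keep the new primary alcohol from attacking the heteroaryl ether.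

Step 4
Reactants: 9 (3R)-3-{[5-bromo-6-(4-methoxybenzyloxy)pyridazin-3-yl]oxy}-3,7-dimethyloct-6-en-1-ol
Product: 10 (3R)-3-{[5-bromo-6-(4-methoxybenzyloxy)pyridazin-3-yl]oxy}-3,7-dimethyloct-6-enal
Conditions: Dess–Martin periodinane, NaHCO3, CH2Cl2, 0 °C to rt; used crude
Reagents that add atoms: none
Why: Dess–Martin oxidation stops at the aldehyde, and the bicarbonate buffer avoids both acid (tertiary ether) and base strong enough to expel the β-heteroaryloxy group.

Step 5
Reactants: 10 (3R)-3-{[5-bromo-6-(4-methoxybenzyloxy)pyridazin-3-yl]oxy}-3,7-dimethyloct-6-enal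
Product: 11 (3RS,5R)-5-{[5-bromo-6-(4-methoxybenzyloxy)pyridazin-3-yl]oxy}-5,9-dimethyldec-8-en-1-yn-3-ol
Conditions: HC≡CMgBr, THF, −78 to −40 °C; NH4Cl (aq) at −40 °C
Reagents that add atoms: ethynylmagnesium bromide, C#C[Mg]Br
Why: Grignard addition of a weakly basic alkynylmagnesium should outrun enolisation of the aldehyde at low temperature, and the cold quench keeps the magnesium alkoxide from attacking the pyridazine. The new carbinol centre forms as both epimers, which is immaterial because it becomes the C4 ketone.

Step 6
Reactants: 11 (3RS,5R)-5-{[5-bromo-6-(4-methoxybenzyloxy)pyridazin-3-yl]oxy}-5,9-dimethyldec-8-en-1-yn-3-ol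
Product: 12 4-bromo-6-{[(3RS,5R)-3-(tert-butyldimethylsilyloxy)-5,9-dimethyldec-8-en-1-yn-5-yl]oxy}-3-(4-methoxybenzyloxy)pyridazine
Conditions: TBSCl, imidazole, DMF, rt
Reagents that add atoms: tert-butyldimethylsilyl chloride, CC(C)(C)[Si](C)(C)Cl
Why: Imidazole-promoted silylation of an unhindered secondary propargylic alcohol under neutral conditions that leave the tertiary ether and the bromide alone. The silyl ether blocks the hydroxyl that could otherwise take over the heteroaryl group (Smiles-type shift) during thermolysis, and its bulk helps to fold the tether.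

Step 7
Reactants: 12 4-bromo-6-{[(3RS,5R)-3-(tert-butyldimethylsilyloxy)-5,9-dimethyldec-8-en-1-yn-5-yl]oxy}-3-(4-methoxybenzyloxy)pyridazine
Product: 14 (2R,4RS)-7-bromo-4-(tert-butyldimethylsilyloxy)-6-(4-methoxybenzyloxy)-2-methyl-2-(4-methylpent-3-en-1-yl)chromane, via bridged diaza cycloadduct 13 (not isolated)
Conditions: 1,3,5-triisopropylbenzene (0.01 M), 2,6-di-tert-butyl-4-methylpyridine (0.2 equiv), degassed, sealed vessel, 200–210 °C
Reagents that add atoms: none
Why: The pyridazine acts as an azadiene through its two oxygen-bearing carbons and the tethered terminal alkyne as dienophile; an intramolecular inverse-electron-demand [4+2] cycloaddition gives the bridged 2,3-diazabicyclo[2.2.2]octatriene 13, which loses dinitrogen irreversibly by retro-[4+2] and leaves benzene ring A. The closest known reaction type is the thermal cyclisation of 3-(alkynyloxy)pyridazines to benzo-fused oxygen heterocycles with loss of nitrogen. Ring B closes in the cycloaddition itself, in the exo sense, as the six-membered tether ring (bond C4a–C8a), while ring A arises by the cycloaddition–cycloreversion pair (bond C5–C6 made, two C–N bonds broken). No stereocentre is created: C2 from 1 and the C4 epimers are spectators, and the bridgehead centres of 13 vanish with the nitrogen. The step needs regioselectivity and chemoselectivity. Regiochemistry is fixed by the four-atom tether O1–C2–C3–C4, which lets the internal alkyne carbon reach only the pyridazine carbon that bears O1, so bromine and the benzyloxy group must land at C7 and C6. Chemoselectivity over ene-type thermal elimination of the tertiary ether and over O-to-N shift of the benzyl group is helped by the fully substituted C2 and the bulky C4 silyloxy group (gem-disubstituent effect), by bromine lowering the diene LUMO, and by the dilute, non-polar, base-buffered medium that removes acid catalysis of both side reactions.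

Step 8
Reactants: 14 (2R,4RS)-7-bromo-4-(tert-butyldimethylsilyloxy)-6-(4-methoxybenzyloxy)-2-methyl-2-(4-methylpent-3-en-1-yl)chromane
Product: 15 (2R,4RS)-7-bromo-6-(4-methoxybenzyloxy)-2-methyl-2-(4-methylpent-3-en-1-yl)chroman-4-ol
Conditions: Bu4NF, THF, 0 °C to rt
Reagents that add atoms: none
Why: Fluoride-induced cleavage of the silyl ether, placed before C4 becomes a ketone so that basic fluoride never meets the base-sensitive β-aryloxy ketone.

Step 9
Reactants: 15 (2R,4RS)-7-bromo-6-(4-methoxybenzyloxy)-2-methyl-2-(4-methylpent-3-en-1-yl)chroman-4-ol
Product: 16 (2R)-7-bromo-6-(4-methoxybenzyloxy)-2-methyl-2-(4-methylpent-3-en-1-yl)chroman-4-one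
Conditions: Dess–Martin periodinane, NaHCO3, CH2Cl2, 0 °C to rt
Reagents that add atoms: none
Why: Dess–Martin oxidation of a benzylic secondary alcohol; both epimers converge on one ketone, and the buffered neutral medium should not open O1–C2.

Step 10
Reactants: 16 (2R)-7-bromo-6-(4-methoxybenzyloxy)-2-methyl-2-(4-methylpent-3-en-1-yl)chroman-4-one
Product: 17 (2R)-7-bromo-2-(4-hydroxy-4-methylpentyl)-6-(4-methoxybenzyloxy)-2-methylchroman-4-one
Conditions: Co(acac)2 (20 mol %), PhSiH3, O2 (1 atm), THF, rt
Reagents that add atoms: dioxygen, O=O
Why: Mukaiyama hydration; hydrogen-atom transfer from a cobalt hydride to the trisubstituted alkene gives the tertiary radical, which is trapped by oxygen and reduced by the silane to the Markovnikov alcohol. The neutral conditions should spare ketone, aryl bromide and benzyl ether, and the still-masked phenol cannot inhibit the radical chain.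

Step 11
Reactants: 17 (2R)-7-bromo-2-(4-hydroxy-4-methylpentyl)-6-(4-methoxybenzyloxy)-2-methylchroman-4-one
Product: 18 (2R)-7-bromo-6-hydroxy-2-(4-hydroxy-4-methylpentyl)-2-methylchroman-4-one
Conditions: DDQ, CH2Cl2/pH 7 buffer, 0 °C to rt
Reagents that add atoms: none
Why: Oxidative cleavage of the 4-methoxybenzyl ether (benzylic hydride abstraction, then hydrolysis of the oxocarbenium ion) under neutral conditions that leave the tertiary alcohol, the aryl bromide and C2 alone. The freed phenol is deactivated towards further oxidation by the ring carbonyl and the bromine.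

## Compound list

1 | (R)-linalool, (3R)-3,7-dimethylocta-1,6-dien-3-ol | CC(C)=CCC[C@@](C)(O)C=C | starting material
2 | 3,6-dichloropyridazine | Clc1ccc(Cl)nn1 | starting material
3 | 4-methoxybenzyl alcohol | COc1ccc(CO)cc1 | starting material
4 | 3-chloro-6-{[(3R)-3,7-dimethylocta-1,6-dien-3-yl]oxy}pyridazine | CC(C)=CCC[C@@](C)(Oc1ccc(Cl)nn1)C=C | intermediate (not isolated)
5 | 3-{[(3R)-3,7-dimethylocta-1,6-dien-3-yl]oxy}-6-(4-methoxybenzyloxy)pyridazine | CC(C)=CCC[C@@](C)(Oc1ccc(OCc2ccc(OC)cc2)nn1)C=C | intermediate
6 | {6-{[(3R)-3,7-dimethylocta-1,6-dien-3-yl]oxy}-3-(4-methoxybenzyloxy)pyridazin-4-yl}magnesium chloride (LiCl complex) | CC(C)=CCC[C@@](C)(Oc1cc([Mg]Cl)c(OCc2ccc(OC)cc2)nn1)C=C | intermediate (not isolated)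
7 | 4-bromo-6-{[(3R)-3,7-dimethylocta-1,6-dien-3-yl]oxy}-3-(4-methoxybenzyloxy)pyridazine | CC(C)=CCC[C@@](C)(Oc1cc(Br)c(OCc2ccc(OC)cc2)nn1)C=C | intermediate
8 | 9-[(3S)-3-{[5-bromo-6-(4-methoxybenzyloxy)pyridazin-3-yl]oxy}-3,7-dimethyloct-6-en-1-yl]-9-borabicyclo[3.3.1]nonane (geometry as in 9; the descriptor changes only because boron ranks below carbon) | CC(C)=CCC[C@](C)(CCB1C2CCCC1CCC2)Oc1cc(Br)c(OCc2ccc(OC)cc2)nn1 | intermediate (not isolated)
9 | (3R)-3-{[5-bromo-6-(4-methoxybenzyloxy)pyridazin-3-yl]oxy}-3,7-dimethyloct-6-en-1-ol | CC(C)=CCC[C@](C)(CCO)Oc1cc(Br)c(OCc2ccc(OC)cc2)nn1 | intermediate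
10 | (3R)-3-{[5-bromo-6-(4-methoxybenzyloxy)pyridazin-3-yl]oxy}-3,7-dimethyloct-6-enal | CC(C)=CCC[C@](C)(CC=O)Oc1cc(Br)c(OCc2ccc(OC)cc2)nn1 | intermediate
11 | (3RS,5R)-5-{[5-bromo-6-(4-methoxybenzyloxy)pyridazin-3-yl]oxy}-5,9-dimethyldec-8-en-1-yn-3-ol (both C3 epimers) | CC(C)=CCC[C@](C)(CC(O)C#C)Oc1cc(Br)c(OCc2ccc(OC)cc2)nn1 | intermediate
12 | 4-bromo-6-{[(3RS,5R)-3-(tert-butyldimethylsilyloxy)-5,9-dimethyldec-8-en-1-yn-5-yl]oxy}-3-(4-methoxybenzyloxy)pyridazine (both C3 epimers) | CC(C)=CCC[C@](C)(CC(O[Si](C)(C)C(C)(C)C)C#C)Oc1cc(Br)c(OCc2ccc(OC)cc2)nn1 | intermediate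
13 | bridged [4+2] adduct of 12: pyran-fused 2,3-diazabicyclo[2.2.2]octa-2,5,7-triene with (R)-configured C2, one bridgehead bonded to O1 and C4a, the other bearing the 4-methoxybenzyloxy group, bromine on the C7=C8 bridge | CC(C)=CCC[C@]1(C)CC(O[Si](C)(C)C(C)(C)C)C2=CC3(OCc4ccc(OC)cc4)N=NC2(O1)C=C3Br | intermediate (not isolated)
14 | (2R,4RS)-7-bromo-4-(tert-butyldimethylsilyloxy)-6-(4-methoxybenzyloxy)-2-methyl-2-(4-methylpent-3-en-1-yl)chromane (both C4 epimers) | CC(C)=CCC[C@]1(C)CC(O[Si](C)(C)C(C)(C)C)c2cc(OCc3ccc(OC)cc3)c(Br)cc2O1 | intermediate
15 | (2R,4RS)-7-bromo-6-(4-methoxybenzyloxy)-2-methyl-2-(4-methylpent-3-en-1-yl)chroman-4-ol (both C4 epimers) | CC(C)=CCC[C@]1(C)CC(O)c2cc(OCc3ccc(OC)cc3)c(Br)cc2O1 | intermediate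
16 | (2R)-7-bromo-6-(4-methoxybenzyloxy)-2-methyl-2-(4-methylpent-3-en-1-yl)chroman-4-one | CC(C)=CCC[C@]1(C)CC(=O)c2cc(OCc3ccc(OC)cc3)c(Br)cc2O1 | intermediate
17 | (2R)-7-bromo-2-(4-hydroxy-4-methylpentyl)-6-(4-methoxybenzyloxy)-2-methylchroman-4-one | CC(C)(O)CCC[C@]1(C)CC(=O)c2cc(OCc3ccc(OC)cc3)c(Br)cc2O1 | intermediate
18 | (2R)-7-bromo-6-hydroxy-2-(4-hydroxy-4-methylpentyl)-2-methylchroman-4-one | CC(C)(O)CCC[C@]1(C)CC(=O)c2cc(O)c(Br)cc2O1 | target

## Step count and least certain steps

Total step count: 11. Longest linear sequence: 11 steps from 1.

Step 7 (key step). The most likely failure is that ene-type thermal elimination of the tertiary heteroaryl ether, or O-to-N shift of the benzyl group, outruns the cycloaddition, because the dialkoxy diene is electron-rich and needs about 200 °C. The fallback makes the diene electron-poor. Starting from 12, DDQ would remove the benzyl group from the imidate oxygen to give the N-unsubstituted pyridazinone F1, and PhNTf2 with Et3N would convert it into the pyridazinyl triflate F2. F2 should cyclise well below the elimination window (about 120–150 °C) to the chromanyl triflate F3. Aqueous Bu4NOH in dioxane followed by Bu4NF would then cleave the sulfonate and the silyl ether to the phenolic diol F4. Selective O-alkylation of the phenol with 4-methoxybenzyl chloride and K2CO3 returns to the route at 15.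

Step 2. The likely failure is poor site selectivity of the deprotonation, since C4–H and C5–H each lie beside an alkoxy group. The fallback buys the bromine position instead of directing it. Commercial 4-bromo-6-chloropyridazin-3(2H)-one F5 would be O-alkylated with 4-methoxybenzyl chloride and Ag2CO3 in toluene (the silver salt favours O over N) to the bromochloro ether F6. The lithium alkoxide of 1 (LiN(SiMe3)2, toluene, 0 °C to rt) should then displace chlorine at C6: lithium coordination to the adjacent ring nitrogen guides it there and that carbon is unflanked, whereas the brominated carbon is shielded by the benzyloxy group. Site selectivity between the two halogens is unproven and is the demand of this variant. This sets out from 1 and returns at 7.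

Step 3. The likely failure is loss of the tertiary allylic heteroaryl ether (ionisation or allylic shift to nitrogen once boron coordinates the ring nitrogen) or incomplete discrimination between the two alkenes. The fallback hydroborates before any heteroaryl ether exists. Starting from 1, 9-BBN then NaBO3·4H2O would give the diol F7, and TIPSCl with imidazole would silylate only the primary hydroxyl to give the silyl ether F8. A bulky silyl group on a primary oxygen has no tendency to move to the tertiary alkoxide. The conditions of step 1 would give the dialkoxypyridazine F9 and those of step 2 the bromide F10. Bu4NF buffered with acetic acid returns to the route at 9, at the cost of two steps.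

Step 5. The likely failure is base-induced β-elimination of the heteroaryloxy group from 10, or transfer of the heteroaryl group to the new alkoxide. The fallback uses a non-basic organochromium nucleophile. Starting from 10, (iodoethynyl)trimethylsilane and CrCl2 in THF (Nozaki–Hiyama–Kishi-type alkynylation) would give the C-silylated alkynol F11. Brief treatment with K2CO3 in methanol at 0 °C returns to the route at 11.

Step 11. The likely failure is over-oxidation of the liberated electron-rich phenol by the quinone, or sluggish cleavage of a phenolic benzyl ether. The fallback removes the benzyl group by acid before the acid-sensitive tertiary alcohol exists. Starting from 16, trifluoroacetic acid with anisole in CH2Cl2 at 0 °C would give the phenol F12, and TBSCl with imidazole the aryl silyl ether F13. The conditions of step 10 would give the tertiary alcohol F14. KHF2 in methanol, a nearly neutral fluoride source that does not endanger C2, returns to the route at 18.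

## Further compounds

F1 | step 7 | 4-bromo-6-{[(3RS,5R)-3-(tert-butyldimethylsilyloxy)-5,9-dimethyldec-8-en-1-yn-5-yl]oxy}pyridazin-3(2H)-one | CC(C)=CCC[C@](C)(CC(O[Si](C)(C)C(C)(C)C)C#C)Oc1cc(Br)c(=O)[nH]n1
F2 | step 7 | 4-bromo-6-{[(3RS,5R)-3-(tert-butyldimethylsilyloxy)-5,9-dimethyldec-8-en-1-yn-5-yl]oxy}pyridazin-3-yl trifluoromethanesulfonate | CC(C)=CCC[C@](C)(CC(O[Si](C)(C)C(C)(C)C)C#C)Oc1cc(Br)c(OS(=O)(=O)C(F)(F)F)nn1
F3 | step 7 | (2R,4RS)-7-bromo-4-(tert-butyldimethylsilyloxy)-2-methyl-2-(4-methylpent-3-en-1-yl)chroman-6-yl trifluoromethanesulfonate | CC(C)=CCC[C@]1(C)CC(O[Si](C)(C)C(C)(C)C)c2cc(OS(=O)(=O)C(F)(F)F)c(Br)cc2O1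
F4 | step 7 | (2R,4RS)-7-bromo-2-methyl-2-(4-methylpent-3-en-1-yl)chromane-4,6-diol | CC(C)=CCC[C@]1(C)CC(O)c2cc(O)c(Br)cc2O1
F5 | step 2 | 4-bromo-6-chloropyridazin-3(2H)-one (purchased) | O=c1[nH]nc(Cl)cc1Br
F6 | step 2 | 4-bromo-6-chloro-3-(4-methoxybenzyloxy)pyridazine | COc1ccc(COc2nnc(Cl)cc2Br)cc1
F7 | step 3 | (3R)-3,7-dimethyloct-6-ene-1,3-diol | CC(C)=CCC[C@@](C)(O)CCO
F8 | step 3 | (3R)-3,7-dimethyl-1-(triisopropylsilyloxy)oct-6-en-3-ol | CC(C)=CCC[C@@](C)(O)CCO[Si](C(C)C)(C(C)C)C(C)C
F9 | step 3 | 3-{[(3R)-3,7-dimethyl-1-(triisopropylsilyloxy)oct-6-en-3-yl]oxy}-6-(4-methoxybenzyloxy)pyridazine | CC(C)=CCC[C@@](C)(Oc1ccc(OCc2ccc(OC)cc2)nn1)CCO[Si](C(C)C)(C(C)C)C(C)C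
F10 | step 3 | 4-bromo-6-{[(3R)-3,7-dimethyl-1-(triisopropylsilyloxy)oct-6-en-3-yl]oxy}-3-(4-methoxybenzyloxy)pyridazine | CC(C)=CCC[C@@](C)(Oc1cc(Br)c(OCc2ccc(OC)cc2)nn1)CCO[Si](C(C)C)(C(C)C)C(C)C
F11 | step 5 | (3RS,5R)-5-{[5-bromo-6-(4-methoxybenzyloxy)pyridazin-3-yl]oxy}-5,9-dimethyl-1-(trimethylsilyl)dec-8-en-1-yn-3-ol | CC(C)=CCC[C@](C)(CC(O)C#C[Si](C)(C)C)Oc1cc(Br)c(OCc2ccc(OC)cc2)nn1
F12 | step 11 | (2R)-7-bromo-6-hydroxy-2-methyl-2-(4-methylpent-3-en-1-yl)chroman-4-one | CC(C)=CCC[C@]1(C)CC(=O)c2cc(O)c(Br)cc2O1
F13 | step 11 | (2R)-7-bromo-6-(tert-butyldimethylsilyloxy)-2-methyl-2-(4-methylpent-3-en-1-yl)chroman-4-one | CC(C)=CCC[C@]1(C)CC(=O)c2cc(O[Si](C)(C)C(C)(C)C)c(Br)cc2O1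
F14 | step 11 | (2R)-7-bromo-6-(tert-butyldimethylsilyloxy)-2-(4-hydroxy-4-methylpentyl)-2-methylchroman-4-one | CC(C)(O)CCC[C@]1(C)CC(=O)c2cc(O[Si](C)(C)C(C)(C)C)c(Br)cc2O1
A1 | alternative 1 | (E)-5-[(2S)-7-bromo-2-methyl-6-(triisopropylsilyloxy)chroman-2-yl]pent-3-en-2-one | CC(=O)/C=C/C[C@]1(C)CCc2cc(O[Si](C(C)C)(C(C)C)C(C)C)c(Br)cc2O1
A2 | alternative 1 | 5-bromo-2-(3-methylbut-3-en-1-yl)-4-(triisopropylsilyloxy)phenol | CC(=C)CCc1cc(O[Si](C(C)C)(C(C)C)C(C)C)c(Br)cc1O
A3 | alternative 1 | methyl vinyl ketone (but-3-en-2-one) | CC(=O)C=C
A4 | alternative 2 | (2R)-7-bromo-6-(methoxymethoxy)-2-methyl-2-[4-methyl-4-(triethylsilyloxy)pentyl]chroman-4-one | CC[Si](CC)(CC)OC(C)(C)CCC[C@]1(C)CC(=O)c2cc(OCOC)c(Br)cc2O1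
A5 | alternative 2 | 1-[4-bromo-5-(methoxymethoxy)-2-{[(2R)-6-methyl-6-(triethylsilyloxy)heptan-2-yl]oxy}phenyl]-2-diazoethan-1-one | CC[Si](CC)(CC)OC(C)(C)CCC[C@@H](C)Oc1cc(Br)c(OCOC)cc1C(=O)C=[N+]=[N-]
A6 | alternative 3 | (2R)-7-bromo-2-methyl-2-[4-methyl-4-(triethylsilyloxy)pentyl]-6-(triisopropylsilyloxy)chroman-4-one | CC[Si](CC)(CC)OC(C)(C)CCC[C@]1(C)CC(=O)c2cc(O[Si](C(C)C)(C(C)C)C(C)C)c(Br)cc2O1
A7 | alternative 3 | 1-bromo-4-iodo-5-{[2,6-dimethyl-6-(triethylsilyloxy)heptan-2-yl]oxy}-2-(triisopropylsilyloxy)benzene | CC[Si](CC)(CC)OC(C)(C)CCCC(C)(C)Oc1cc(Br)c(O[Si](C(C)C)(C(C)C)C(C)C)cc1I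
A8 | alternative 3 | carbon monoxide | [C-]#[O+]
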